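**Retrosynthetic overview**

1. Upper half (all carbons of the future chromanone plus the ArCH–O carbon): ketone 1 → tribenzyl ether 2; with aldehyde 3 → chalcone 4 → epoxide 5 → bromohydrin 6 → racemic 3-bromo-1,2-dione 7.
2. Key disconnection, dihydrofuran ring (formed first): formal [3+2] cycloaddition of 7 with the C8=C7–OH unit of ring A of natural (−)-epiafzelechin 8 (aldol adduct 9, then O-alkylation) gives 10. This step is a stepwise annulation, not a concerted pericyclic reaction; no concerted cycloaddition, electrocyclization or sigmatropic shift maps soundly onto this ring with its tertiary carbinol.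
3. Global debenzylation gives hexaphenol 11.
4. Last disconnection, chromanone ring together with the cyclohexadienone (formed last): the aryl ether C–O bond to flavan C8 is closed by oxidative dearomatization of 11 through iodane 12 to target 13.
5. Stereochemistry: C2 and C3 are bought in 8. The two furan centres are set relative to each other in step 6, but their sense relative to the flavan is essentially uncontrolled and needs a diastereomer separation. The quaternary carbon is fixed in step 8 by the cis-only tether.

Assumption: the target is exactly the stereoisomer of the given SMILES, and natural (−)-epiafzelechin (2R,3R) is bought as a single enantiomer.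

Flavan numbering (C2, C3, C5, C7, C8) is used for the lower half. In the names of 10 and 11 the furo[2,3-h]chromene numbering applies (C8 = ArCH–O, C9 = carbinol).

**Route**

Step 1
Reactants: 1 2',4',6'-trihydroxyacetophenone
Product: 2 1-[2,4,6-tris(benzyloxy)phenyl]ethanone
Conditions: BnBr (3.6 equiv), K2CO3 (4 equiv), DMF, 80 °C
Reagents that add atoms: benzyl bromide BrCc1ccccc1
Why: Williamson etherification with excess benzyl bromide in hot DMF also alkylates the two hydrogen-bonded ortho hydroxyls, masking the phenols that would otherwise cyclize onto the electrophilic carbons made later.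

Step 2
Reactants: 2 1-[2,4,6-tris(benzyloxy)phenyl]ethanone, 3 4-(benzyloxy)benzaldehyde
Product: 4 (E)-3-[4-(benzyloxy)phenyl]-1-[2,4,6-tris(benzyloxy)phenyl]prop-2-en-1-one
Conditions: KOH (50% aq), EtOH/THF, rt, 24 h
Reagents that add atoms: none
Why: Claisen–Schmidt (crossed aldol) condensation with a non-enolizable aldehyde and E1cB dehydration gives the thermodynamic E-enone, and without a free 2'-hydroxyl no flavanone can form.

Step 3
Reactants: 4 (E)-chalcone
Product: 5 rac-trans-{3-[4-(benzyloxy)phenyl]oxiran-2-yl}[2,4,6-tris(benzyloxy)phenyl]methanone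
Conditions: 30% H2O2, 2 M NaOH, MeOH/THF, 0 °C to rt
Reagents that add atoms: hydrogen peroxide OO
Why: Weitz–Scheffer nucleophilic epoxidation (conjugate addition of hydroperoxide, then closure with loss of hydroxide) gives the trans-epoxide as a racemate whose configuration is not carried forward.

Step 4
Reactants: 5 rac-trans-epoxy ketone
Product: 6 rac-(2R*,3S*)-3-bromo-3-[4-(benzyloxy)phenyl]-2-hydroxy-1-[2,4,6-tris(benzyloxy)phenyl]propan-1-one
Conditions: LiBr (3 equiv), AcOH (3 equiv), THF, 0 °C to rt
Reagents that add atoms: lithium bromide [Li+].[Br-]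
Why: Acid-assisted epoxide opening (halohydrin formation) by bromide occurs with inversion at the benzylic carbon, which is activated by the 4-benzyloxyphenyl group and is remote from the deactivating carbonyl.

Step 5
Reactants: 6 rac-bromohydrin
Product: 7 rac-3-bromo-3-[4-(benzyloxy)phenyl]-1-[2,4,6-tris(benzyloxy)phenyl]propane-1,2-dione
Conditions: Dess–Martin periodinane (1.3 equiv), CH2Cl2, 0 °C to rt; used crude
Reagents that add atoms: none
Why: Dess–Martin oxidation with pentavalent iodine turns the α-hydroxy ketone into the 1,2-dione under non-basic conditions that spare the benzylic bromide; the bromide-bearing carbon is now enolizable, so 7 is an equilibrating racemate.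

Step 6
Reactants: 7 rac-3-bromo-1,2-dione, 8 (−)-epiafzelechin [(2R,3R)-2-(4-hydroxyphenyl)chromane-3,5,7-triol]
Product: 10 [(2R,3R,8S,9S)-8-[4-(benzyloxy)phenyl]-3,5,9-trihydroxy-2-(4-hydroxyphenyl)-3,4,8,9-tetrahydro-2H-furo[2,3-h]chromen-9-yl][2,4,6-tris(benzyloxy)phenyl]methanone, via aldol adduct 9 (not isolated)
Conditions: 8 (1.0 equiv), 7 (1.2 equiv), NaHCO3 (2.5 equiv), degassed THF/H2O (4:1), 0 °C to rt, Ar; chromatography, then preparative HPLC
Reagents that add atoms: none
Why: Formal [3+2] cycloaddition of the interrupted Feist–Benary type: the phloroglucinol-like C8 of ring A (the more nucleophilic ring position, as in 4→8 proanthocyanidin bonds) adds to the most electrophilic central carbonyl of 7 to give carbinol 9, and the neighbouring 7-phenoxide then displaces bromide with inversion (5-exo-tet), so the aryl ends up on the oxygen-bearing carbon; because 7 epimerizes and the aldol is reversible, closure is expected to run through the less hindered transition state to the ring with aryl trans to aroyl (cis to OH), while the remote (2R,3R) centres bias the face only weakly, so the (8S,9S) isomer 10 must be separated from its (8R,9R) diastereomer (roughly 1:1 expected) and from the minor C6 regioisomer.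

Step 7
Reactants: 10 tetra-O-benzyl annulation product
Product: 11 [(2R,3R,8S,9S)-3,5,9-trihydroxy-2,8-bis(4-hydroxyphenyl)-3,4,8,9-tetrahydro-2H-furo[2,3-h]chromen-9-yl](2,4,6-trihydroxyphenyl)methanone
Conditions: H2 (1 atm), 20% Pd(OH)2/C, THF/MeOH (1:1), rt
Reagents that add atoms: none
Why: Catalytic hydrogenolysis of the four aryl benzyl ethers is neutral, which avoids acid-induced dehydration of the tertiary benzylic alcohol to the benzofuran, and the cyclic benzylic ethers and the hindered aryl ketone react far more slowly than O-benzyl groups.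

Step 8
Reactants: 11 hexaphenol
Product: 13 target CNP0170480.3, via aryloxy(phenyl)iodine acetate 12 (not isolated)
Conditions: PhI(OAc)2 (1.05 equiv), (CF3)2CHOH/MeCN (1:4), −20 °C to 0 °C
Reagents that add atoms: none
Why: Oxidative dearomatization with trivalent iodine: ligand exchange at the electron-richest phenol (5-OH of ring A) gives 12, and the ortho hydroxyl of the aroyl group attacks the para carbon (flavan C8) as iodobenzene leaves, forming the 4,4-disubstituted cyclohexa-2,5-dienone and the chromanone ring in one event; the two-atom tether from the carbinol carbon allows only cis fusion, so the quaternary centre is set by the carbinol centre.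

**Compound list**

1 | 2',4',6'-trihydroxyacetophenone | CC(=O)c1c(O)cc(O)cc1O | starting material
2 | 1-[2,4,6-tris(benzyloxy)phenyl]ethanone | CC(=O)c1c(OCc2ccccc2)cc(OCc2ccccc2)cc1OCc1ccccc1 | intermediate
3 | 4-(benzyloxy)benzaldehyde | O=Cc1ccc(OCc2ccccc2)cc1 | starting material
4 | (E)-3-[4-(benzyloxy)phenyl]-1-[2,4,6-tris(benzyloxy)phenyl]prop-2-en-1-one | O=C(/C=C/c1ccc(OCc2ccccc2)cc1)c1c(OCc2ccccc2)cc(OCc2ccccc2)cc1OCc1ccccc1 | intermediate
5 | rac-trans-{3-[4-(benzyloxy)phenyl]oxiran-2-yl}[2,4,6-tris(benzyloxy)phenyl]methanone (racemate, one enantiomer drawn) | O=C([C@H]1O[C@@H]1c1ccc(OCc2ccccc2)cc1)c1c(OCc2ccccc2)cc(OCc2ccccc2)cc1OCc1ccccc1 | intermediate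
6 | rac-(2R*,3S*)-3-bromo-3-[4-(benzyloxy)phenyl]-2-hydroxy-1-[2,4,6-tris(benzyloxy)phenyl]propan-1-one (racemate, one enantiomer drawn) | O=C([C@@H](O)[C@@H](Br)c1ccc(OCc2ccccc2)cc1)c1c(OCc2ccccc2)cc(OCc2ccccc2)cc1OCc1ccccc1 | intermediate
7 | rac-3-bromo-3-[4-(benzyloxy)phenyl]-1-[2,4,6-tris(benzyloxy)phenyl]propane-1,2-dione | O=C(C(=O)C(Br)c1ccc(OCc2ccccc2)cc1)c1c(OCc2ccccc2)cc(OCc2ccccc2)cc1OCc1ccccc1 | intermediate
8 | (−)-epiafzelechin, (2R,3R)-2-(4-hydroxyphenyl)chromane-3,5,7-triol | Oc1cc(O)c2C[C@@H](O)[C@@H](c3ccc(O)cc3)Oc2c1 | starting material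
9 | aldol adduct: epiafzelechin bearing at C8 the tertiary carbinol C(OH)[CO-C6H2(OBn)3]-CHBr-C6H4OBn (the diastereomer that closes to 10) | Oc1cc(O)c([C@@](O)(C(=O)c4c(OCc5ccccc5)cc(OCc5ccccc5)cc4OCc5ccccc5)[C@H](Br)c3ccc(OCc5ccccc5)cc3)c2c1C[C@@H](O)[C@@H](c1ccc(O)cc1)O2 | intermediate
10 | [(2R,3R,8S,9S)-8-[4-(benzyloxy)phenyl]-3,5,9-trihydroxy-2-(4-hydroxyphenyl)-3,4,8,9-tetrahydro-2H-furo[2,3-h]chromen-9-yl][2,4,6-tris(benzyloxy)phenyl]methanone (8-aryl cis to 9-OH) | Oc1cc2O[C@@H](c3ccc(OCc5ccccc5)cc3)[C@](O)(C(=O)c4c(OCc5ccccc5)cc(OCc5ccccc5)cc4OCc5ccccc5)c2c2c1C[C@@H](O)[C@@H](c1ccc(O)cc1)O2 | intermediate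
11 | [(2R,3R,8S,9S)-3,5,9-trihydroxy-2,8-bis(4-hydroxyphenyl)-3,4,8,9-tetrahydro-2H-furo[2,3-h]chromen-9-yl](2,4,6-trihydroxyphenyl)methanone | Oc1cc2O[C@@H](c3ccc(O)cc3)[C@](O)(C(=O)c4c(O)cc(O)cc4O)c2c2c1C[C@@H](O)[C@@H](c1ccc(O)cc1)O2 | intermediate
12 | 5-O-[acetoxy(phenyl)iodanyl] derivative of 11 (trivalent iodine) | CC(=O)OI(c6ccccc6)Oc1cc2O[C@@H](c3ccc(O)cc3)[C@](O)(C(=O)c4c(O)cc(O)cc4O)c2c2c1C[C@@H](O)[C@@H](c1ccc(O)cc1)O2 | intermediate
13 | target CNP0170480.3 (C30H22O11): ring A of the (2R,3R)-flavan is a cyclohexa-2,5-dienone whose quaternary carbon (S) carries the aryl ether oxygen of a cis-fused 3,5,7-trihydroxychroman-4-one and is fused to the dihydrofuran with (S)-CH(4-hydroxyphenyl)–O and (R)-carbinol, aryl cis to OH | O=C1C=C2O[C@@H](c3ccc(O)cc3)[C@]3(O)C(=O)c4c(O)cc(O)cc4O[C@]23C2=C1C[C@@H](O)[C@@H](c1ccc(O)cc1)O2 | target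

(The carbinol descriptor changes from S in 10 and 11 to R in 13 only because the CIP priorities change on dearomatization; the spatial arrangement is the same.)

**Totals and risks**

Total step count: 8. Longest linear sequence: 8 steps (1 to 13); building block 8 enters at step 6.

The three steps most likely to fail are 6, 8 and 7.

Step 6 is the weakest. Possible failures are O-alkylation of the other phenols, attack by C6 instead of C8, C-alkylation at the bromide carbon (which would invert the regiochemistry), and poor facial selectivity. Even if all else works, about half the material is the unwanted (8R,9R) diastereomer. The fallback sets out from 7 (with 8) and comes back at 10, and it removes the halide so that the C–C bond is fixed before the C–O bond. Kornblum oxidation of 7 (DMSO, NaHCO3, rt) gives 1-[4-(benzyloxy)phenyl]-3-[2,4,6-tris(benzyloxy)phenyl]propane-1,2,3-trione F1. Its central carbonyl undergoes Friedel–Crafts hydroxyalkylation at C8 of 8 (Sc(OTf)3 5 mol%, MeCN/THF, rt) to give the C8 carbinol adduct F2. NaBH4 (MeOH, −20 °C) reduces only the unhindered 4-benzyloxyphenyl ketone, giving the benzylic alcohol F3. Pyridinium tosylate in CH2Cl2 then closes the ether from the 7-OH by an SN1 substitution at the 4-benzyloxybenzylic carbon under thermodynamic control (aryl trans to aroyl), giving 10. The diastereomer separation is still needed.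

Step 7 may cleave the two cyclic benzylic C–O bonds or the tertiary benzylic alcohol along with the benzyl ethers. The fallback sets out from 10 and comes back at 11 and abandons reduction: Lewis-acid dealkylation with BCl3 and pentamethylbenzene as cation scavenger (CH2Cl2, −78 °C), in which chelation to the ketone speeds the ortho ethers. This fallback makes no new compound (F0).

Step 8 must pick one of six phenols, and capture at the ortho carbon or over-oxidation of the 4-hydroxyphenyl rings can compete. The fallback sets out from 11 and comes back at 13 and separates oxidation from ring closure. PhI(OAc)2 in MeOH at −40 °C lets the solvent trap the para position, giving the para-quinol methyl ether F4. Catalytic CF3CO2H in (CF3)2CHOH at 0 °C then ionizes the C–OMe bond, and the ortho hydroxyl of the aroyl group closes the chromanone ring with loss of methanol to give 13.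

**Further compounds**

F1 | step 6 | 1-[4-(benzyloxy)phenyl]-3-[2,4,6-tris(benzyloxy)phenyl]propane-1,2,3-trione | O=C(C(=O)C(=O)c1ccc(OCc2ccccc2)cc1)c1c(OCc2ccccc2)cc(OCc2ccccc2)cc1OCc1ccccc1
F2 | step 6 | C8 carbinol adduct of 8 with F1 (open hydroxy-dione form, in equilibrium with its five-membered hemiketal) | Oc1cc(O)c([C@@](O)(C(=O)c4c(OCc5ccccc5)cc(OCc5ccccc5)cc4OCc5ccccc5)C(=O)c3ccc(OCc5ccccc5)cc3)c2c1C[C@@H](O)[C@@H](c1ccc(O)cc1)O2
F3 | step 6 | benzylic alcohol from F2 (both epimers at the new CH–OH carbon) | Oc1cc(O)c([C@@](O)(C(=O)c4c(OCc5ccccc5)cc(OCc5ccccc5)cc4OCc5ccccc5)C(O)c3ccc(OCc5ccccc5)cc3)c2c1C[C@@H](O)[C@@H](c1ccc(O)cc1)O2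
F0 | step 7 | none | none
F4 | step 8 | para-quinol methyl ether of 11 (methoxy on the former flavan C8, both epimers at that carbon) | O=C1C=C2O[C@@H](c3ccc(O)cc3)[C@](O)(C(=O)c4c(O)cc(O)cc4O)C2(OC)C2=C1C[C@@H](O)[C@@H](c1ccc(O)cc1)O2
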